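**Plan**
Numbering (chromen-4-one): O1, C2 (chain), C3, C4 (C=O), C4a, C5 (carbinol), C6, C7, C8, C8a; ring A is the pyranone, ring B the carbocycle.
Enabling feature: C5–C4a=C8a–C8 is a 1-hydroxydiene whose central bond lies in ring A, so ring B is the [4+2] adduct of the photoenol of a 3-formyl-2-methyl-4-pyranone with a two-carbon unit C6–C7.
Retrosynthesis: C6–H goes back to C6–SO2Ph; C5–C6 and C7–C8 are cut together; the formyl carbon (C5) goes back to an ester; ring A is cut at C4–C4a and O1–C8a into an acylketene and an enaminoester.
Forward: the C18 acid is joined to Meldrum's acid, ring A is closed with the enaminoester, the ester is taken to the aldehyde, ring B is closed by light, and the sulfonyl group is removed.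
Stereochemistry: the Z alkene comes with the purchased acid; C5 is set during ring-B closure by a chiral titanium chelate spanning the C4 carbonyl and the dienol oxygen.

Key step: step 6

Assumption: only one face of the titanium-bound dienol is left open by TADDOL, used as the enantiomer leading to the 5R adduct; this has no precedent on a pyranone, and the sense of induction is not assigned in advance.

**Route**

Step 1
Reactants: 1 (13Z)-octadec-13-enoic acid; 2 Meldrum's acid
Product: 3 5-[(13Z)-1-hydroxyoctadec-13-en-1-ylidene]-2,2-dimethyl-1,3-dioxane-4,6-dione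
Conditions: DCC, DMAP, CH2Cl2, 0 °C to rt; cold aq. KHSO4 wash; used crude
Reagents that add atoms: none
Why: DCC activates the acid and DMAP passes the acyl group to C5 of Meldrum's acid (carbodiimide-mediated C-acylation of Meldrum's acid), conditions under which the isolated Z alkene is inert.

Step 2
Reactants: 4 ethyl acetoacetate
Product: 5 ethyl (2E)-3-(pyrrolidin-1-yl)but-2-enoate
Conditions: pyrrolidine, toluene, reflux, Dean–Stark trap
Reagents that add atoms: pyrrolidine, C1CCNC1
Why: Condensation of the ketone with a secondary amine under azeotropic removal of water should give the conjugated E enaminoester (enamine formation).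

Step 3
Reactants: 3 5-[(13Z)-1-hydroxyoctadec-13-en-1-ylidene]-2,2-dimethyl-1,3-dioxane-4,6-dione; 5 ethyl (2E)-3-(pyrrolidin-1-yl)but-2-enoate
Product: 8 ethyl 6-[(12Z)-heptadec-12-en-1-yl]-2-methyl-4-oxo-4H-pyran-3-carboxylate, via acylketene 6 (not isolated), via C-acylated enaminoester 7 (not isolated)
Conditions: 3 added slowly to 5 (1.5 equiv), dry toluene, 100 °C; then TsOH·H2O, 60 °C
Reagents that add atoms: none
Why: Above about 80 °C the acyl Meldrum's acid should lose acetone and CO2 to give acylketene 6, the nucleophilic α-carbon of the enaminoester (kept in excess) should attack the ketene carbon to give 7, and acid then lets the enol oxygen of the side-chain ketone displace pyrrolidine from the push–pull double bond to close ring A (acylketene–enamine synthesis of 4-pyranones, a formal [4+2] annulation).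

Step 4
Reactants: 8 ethyl 6-[(12Z)-heptadec-12-en-1-yl]-2-methyl-4-oxo-4H-pyran-3-carboxylate
Product: 9 6-[(12Z)-heptadec-12-en-1-yl]-3-(hydroxymethyl)-2-methyl-4H-pyran-4-one
Conditions: iBu2AlH (2.2 equiv), CH2Cl2, −78 °C; aq. potassium sodium tartrate (KNaC4H4O6)
Reagents that add atoms: none
Why: At −78 °C iBu2AlH should reduce the ester by 1,2-addition faster than it attacks the pyranone carbonyl, a doubly vinylogous ester of low electrophilicity, while the methyl group hinders hydride delivery to C2 (aluminium hydride reduction of an ester to the primary alcohol).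

Step 5
Reactants: 9 6-[(12Z)-heptadec-12-en-1-yl]-3-(hydroxymethyl)-2-methyl-4H-pyran-4-one
Product: 10 6-[(12Z)-heptadec-12-en-1-yl]-2-methyl-4-oxo-4H-pyran-3-carbaldehyde
Conditions: Dess–Martin periodinane, CH2Cl2, 0 °C to rt
Reagents that add atoms: none
Why: Dess–Martin oxidation of the primary alcohol should stop at the non-enolizable aldehyde, and its neutral conditions should leave the pyranone and the Z alkene untouched.

Step 6
Reactants: 10 6-[(12Z)-heptadec-12-en-1-yl]-2-methyl-4-oxo-4H-pyran-3-carbaldehyde; 11 phenyl vinyl sulfone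
Product: 13 (5R,6S)-2-[(12Z)-heptadec-12-en-1-yl]-5-hydroxy-6-(phenylsulfonyl)-5,6,7,8-tetrahydro-4H-chromen-4-one, via photodienol 12 (not isolated)
Conditions: Ti(OiPr)4 (tetravalent titanium, 2 equiv), TADDOL (2.2 equiv, the enantiomer that delivers the 5R adduct), toluene, rt; then 11 (3 equiv), degassed, 365 nm LED, −20 °C; aq. NaHCO3
Reagents that add atoms: none
Why: Proposed new method: excitation of the formyl n→π* band at 365 nm should be followed by a 1,5-hydrogen shift from the methyl group on C2 of 10 (C8 of the product) to the formyl oxygen, giving the hydroxy-ortho-quinodimethane 12, whose long-lived isomer has the hydroxyl turned toward the C4 carbonyl and should be held by titanium as a six-membered dienolate chelate; suprafacial [4+2] addition of the electron-poor vinyl sulfone to this electron-rich diene then forms C7–C8 and C5–C6 and restores the pyranone. The closest known reaction type is the photoenolization/Diels–Alder reaction of 2-methylbenzaldehydes with electron-poor alkenes promoted by Ti(OiPr)4 and TADDOL-type diols, which has not been run on a 4-pyranone aldehyde or with two-point binding inside the diene itself. Ring B closes by an intermolecular Diels–Alder cycloaddition in which both new bonds are made across the exocyclic diene termini C5 and C8. C5 is controlled by the aryl groups of Ti(TADDOLate), which should cover one face of the planar chelate so that the sulfone adds to the open face, whereas C6 follows from endo approach of the sulfonyl group (cis to the hydroxyl) and is of no consequence because the group is removed. The only selectivity the step needs is facial selectivity at C5, secured by the rigid chelate between the C4 carbonyl and the C5 oxygen; the expected regiochemistry (C8 methylene, the larger HOMO coefficient, to the β-carbon of the sulfone) is not required. Enolization should be easier than in the benzene series because the pyranone gives up little aromatic stabilization, and the carbinol appears only once C4a is sp2 again, so it is not exposed to elimination during the cycloaddition.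

Step 7
Reactants: 13 (5R,6S)-2-[(12Z)-heptadec-12-en-1-yl]-5-hydroxy-6-(phenylsulfonyl)-5,6,7,8-tetrahydro-4H-chromen-4-one
Product: 14 (5S)-2-[(12Z)-heptadec-12-en-1-yl]-5-hydroxy-5,6,7,8-tetrahydro-4H-chromen-4-one
Conditions: Na(Hg) (6% Na), Na2HPO4, MeOH–THF, −20 °C
Reagents that add atoms: none
Why: Electron transfer from Na(Hg) to the phenylsulfonyl group should cleave the C6–S bond and methanol protonates the C6 carbanion (reductive desulfonylation), while the phosphate buffer and low temperature hold back alkoxide-driven dehydration or ring opening; C5 is not involved (its descriptor changes from R to S only because C6 loses priority) and the isolated Z alkene is inert.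

**Compound list**
1 | (13Z)-octadec-13-enoic acid | CCCC/C=C\CCCCCCCCCCCC(=O)O | starting material
2 | Meldrum's acid (2,2-dimethyl-1,3-dioxane-4,6-dione) | CC1(C)OC(=O)CC(=O)O1 | starting material
3 | 5-[(13Z)-1-hydroxyoctadec-13-en-1-ylidene]-2,2-dimethyl-1,3-dioxane-4,6-dione (acyl Meldrum's acid, enol form) | CCCC/C=C\CCCCCCCCCCCC(O)=C1C(=O)OC(C)(C)OC1=O | intermediate
4 | ethyl acetoacetate | CCOC(=O)CC(C)=O | starting material
5 | ethyl (2E)-3-(pyrrolidin-1-yl)but-2-enoate | CCOC(=O)/C=C(\C)N1CCCC1 | intermediate
6 | acylketene, (15Z)-icosa-1,15-diene-1,3-dione | CCCC/C=C\CCCCCCCCCCCC(=O)C=C=O | intermediate (not isolated)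
7 | ethyl (17Z)-3,5-dioxo-2-[1-(pyrrolidin-1-yl)ethylidene]docos-17-enoate (geometry of the push–pull double bond not fixed) | CCCC/C=C\CCCCCCCCCCCC(=O)CC(=O)C(C(=O)OCC)=C(C)N1CCCC1 | intermediate (not isolated)
8 | ethyl 6-[(12Z)-heptadec-12-en-1-yl]-2-methyl-4-oxo-4H-pyran-3-carboxylate | CCCC/C=C\CCCCCCCCCCCc1cc(=O)c(C(=O)OCC)c(C)o1 | intermediate
9 | 6-[(12Z)-heptadec-12-en-1-yl]-3-(hydroxymethyl)-2-methyl-4H-pyran-4-one | CCCC/C=C\CCCCCCCCCCCc1cc(=O)c(CO)c(C)o1 | intermediate
10 | 6-[(12Z)-heptadec-12-en-1-yl]-2-methyl-4-oxo-4H-pyran-3-carbaldehyde | CCCC/C=C\CCCCCCCCCCCc1cc(=O)c(C=O)c(C)o1 | intermediate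
11 | phenyl vinyl sulfone | C=CS(=O)(=O)c1ccccc1 | starting material
12 | (3Z)-6-[(12Z)-heptadec-12-en-1-yl]-3-(hydroxymethylidene)-2-methylidene-2,3-dihydro-4H-pyran-4-one (hydroxyl toward the C4 carbonyl; held on titanium as its dienolate) | CCCC/C=C\CCCCCCCCCCCC1=CC(=O)/C(=C\O)C(=C)O1 | intermediate (not isolated)
13 | (5R,6S)-2-[(12Z)-heptadec-12-en-1-yl]-5-hydroxy-6-(phenylsulfonyl)-5,6,7,8-tetrahydro-4H-chromen-4-one (hydroxyl and sulfonyl cis) | CCCC/C=C\CCCCCCCCCCCc1cc(=O)c2c(o1)CC[C@H](S(=O)(=O)c3ccccc3)[C@@H]2O | intermediate
14 | (5S)-2-[(12Z)-heptadec-12-en-1-yl]-5-hydroxy-5,6,7,8-tetrahydro-4H-chromen-4-one | CCCC/C=C\CCCCCCCCCCCc1cc(=O)c2c(o1)CCC[C@@H]2O | target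

**Count**
Total steps: 7. Longest linear sequence: 6 steps (steps 1, 3, 4, 5, 6, 7 from acid 1); step 2 is a one-step side branch.

**Steps most likely to fail**

1. Step 6.
- What may go wrong: titanium may bind the ground-state aldehyde through the formyl and C4 oxygens and so turn the formyl oxygen away from the methyl group, shutting down the hydrogen shift. The pyranone may undergo its own photorearrangement. The sulfone may add with poor facial selectivity.
- Fallback (known chemistry, gives up the photochemical ring closure): it sets out from 3 and returns to the route at 14. Heating 3 with cyclohexane-1,3-dione in toluene (Et3N, with catalytic DMAP for the O-to-C acyl shift if the enol ester forms first) should trap the acylketene as 2-[(15Z)-3-oxoicos-15-enoyl]cyclohexane-1,3-dione F1. TsOH in refluxing toluene should cyclodehydrate this to 2-[(12Z)-heptadec-12-en-1-yl]-7,8-dihydro-4H-chromene-4,5(6H)-dione F2. CBS reduction of the C5 ketone (catecholborane, (R)-2-methyl-CBS-oxazaborolidine, toluene, −78 °C; sense assigned by analogy with 1-tetralone) should then give 14, since the doubly vinylogous C4 carbonyl is far less electrophilic.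

2. Step 4.
- What may go wrong: hydride may be delivered to C2 or C4 of the pyranone (ring reduction or ring opening) in competition with ester reduction.
- Fallback (no nucleophilic hydride): it sets out from 8 and returns at 10, bypassing steps 4 and 5. Me3SnOH in 1,2-dichloroethane at 80 °C should cleave the ester to 6-[(12Z)-heptadec-12-en-1-yl]-2-methyl-4-oxo-4H-pyran-3-carboxylic acid F3. SOCl2 with catalytic DMF should give 6-[(12Z)-heptadec-12-en-1-yl]-2-methyl-4-oxo-4H-pyran-3-carbonyl chloride F4. Bu3SnH with catalytic Pd(PPh3)4 (zerovalent palladium) in THF should reduce the acid chloride to 10.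

3. Step 7.
- What may go wrong: methoxide may build up and cause loss of water across C5–C6, or the C5 alkoxide may expel the sulfonyl carbanion and open ring B, with erosion of configuration at C5 on re-closure. Electron transfer to the pyranone is a further risk.
- Fallback (carbinol masked before the C–S cleavage): it sets out from 13 and returns at 14. TBSOTf and 2,6-lutidine in CH2Cl2 should give (5R,6S)-5-[(tert-butyldimethylsilyl)oxy]-2-[(12Z)-heptadec-12-en-1-yl]-6-(phenylsulfonyl)-5,6,7,8-tetrahydro-4H-chromen-4-one F5. The same buffered Na(Hg) reduction should give (5S)-5-[(tert-butyldimethylsilyl)oxy]-2-[(12Z)-heptadec-12-en-1-yl]-5,6,7,8-tetrahydro-4H-chromen-4-one F6. HF·pyridine in THF should then free 14.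

**Further compounds**
F1 | step 6 | 2-[(15Z)-3-oxoicos-15-enoyl]cyclohexane-1,3-dione | CCCC/C=C\CCCCCCCCCCCC(=O)CC(=O)C1C(=O)CCCC1=O
F2 | step 6 | 2-[(12Z)-heptadec-12-en-1-yl]-7,8-dihydro-4H-chromene-4,5(6H)-dione | CCCC/C=C\CCCCCCCCCCCc1cc(=O)c2c(o1)CCCC2=O
F3 | step 4 | 6-[(12Z)-heptadec-12-en-1-yl]-2-methyl-4-oxo-4H-pyran-3-carboxylic acid | CCCC/C=C\CCCCCCCCCCCc1cc(=O)c(C(=O)O)c(C)o1
F4 | step 4 | 6-[(12Z)-heptadec-12-en-1-yl]-2-methyl-4-oxo-4H-pyran-3-carbonyl chloride | CCCC/C=C\CCCCCCCCCCCc1cc(=O)c(C(=O)Cl)c(C)o1
F5 | step 7 | (5R,6S)-5-[(tert-butyldimethylsilyl)oxy]-2-[(12Z)-heptadec-12-en-1-yl]-6-(phenylsulfonyl)-5,6,7,8-tetrahydro-4H-chromen-4-one | CCCC/C=C\CCCCCCCCCCCc1cc(=O)c2c(o1)CC[C@H](S(=O)(=O)c3ccccc3)[C@@H]2O[Si](C)(C)C(C)(C)C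
F6 | step 7 | (5S)-5-[(tert-butyldimethylsilyl)oxy]-2-[(12Z)-heptadec-12-en-1-yl]-5,6,7,8-tetrahydro-4H-chromen-4-one | CCCC/C=C\CCCCCCCCCCCc1cc(=O)c2c(o1)CCC[C@@H]2O[Si](C)(C)C(C)(C)C
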